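A small charge of electrophile has to be carried most of the way by a nucleophile that also consumes itself, so the unknown is how much nucleophile goes in.

electrophile 22 mM; gas 12 mM (held); scavenger 33.0 mM; time 8.0 h

    gas ⇌ free base, rate k1*(csat - [free base]) (k1 = 1.47 × 10⁻⁴ /s, csat = 12 mM)
    acid set free + scavenger → scavenged by-product (k2 = 0.00746 /M/s)
    acid set free + free base ⇌ salt of the base (K3 = 9.6 × 10⁵ /M, k3 = 0.0730 /M/s)
    electrophile + acid set free ⇌ idle adduct, settled at all times (K4 = 33.2 /M)
    2 nucleophile → self-condensation product (k5 = 0.00123 /M/s)
    electrophile + nucleophile → acid set free + target (k6 = 0.00234 /M/s)
    nucleophile + acid set free ⇌ protonated nucleophile, settled at all times (K7 = 4.23 × 10⁵ /M)

* the concentration of nucleophile at which the part of the electrophile that has reacted at 8.0 h is just 80 %, in mM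

- amounts and yields of acid set free count idle adduct too
- a step written with two of one species runs at k times the square of its concentration and takes two of it each time
- at the start none of free base is dissolved
- the amount of nucleophile is what is sought; it is there from the start
- what has gone from electrophile into another species counts as reacted, even if it can come back
- run time (flask): 8.0 h

To leave 20.0 % of the electrophile, a steady nucleophile, in a pseudo-first-order reckoning, has to average 23.9 mM, which looks modest. The objection is that nucleophile does not stay steady. It uses itself as fast as coupling with the electrophile uses it where its concentration equals the electrophile's times the selectivity factor, the coupling constant over twice the self-condensation constant, 0.951. With the electrophile as charged, that crossing lies at 20.9 mM, and the average wanted stands above it. Self-condensation by itself brings a large charge down to about 14.1 mM at the asked time, less than that average, so the charge must start far higher.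

Counting self-condensation as the one drain, the electrophile left is one plus twice the self-condensation constant times charge times time, raised to minus the factor, and this asks for 62.5 mM. But each coupling sets acid free, which may take a second nucleophile. Scavenger and free base, the latter taken at saturation although none is dissolved at the start, reckon to remove free acid at 4.04 /h, yet beside nucleophile at about 14.1 mM so little of the acid stands free that its removal reckons to 1480 h, much longer than the run. So each turnover is reckoned at two nucleophiles, which adds 35.2 mM and gives 97.7 mM. One doubt remains: at that charge self-condensation has a first half-life of 1.16 h, shorter than the run, so the added nucleophile does not all survive, and my figure is low.

The forecast gives 115 mM, more than my reckoning, holding that “each electrophile turnover effectively uses two nucleophiles”.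

The flask needs 114 mM, which the forecast meets within its margin. At 0.549 h, self-condensation was using nucleophile 4.5 times as fast as coupling. At this charge, twice the self-condensation constant times charge times time is larger than one, so in the self-condensation reckoning above the electrophile left goes nearly as the charge to the power minus 0.951. A quarter more nucleophile then reckons to 83.8 % reacted, and the run with that charge gives 84.0 %.

The constants belong to no real substance; the result is computed.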